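## The problem

Pharbinilic acid is a benzofuran (ring A, C1–C5 and C10 in gibberellin numbering, with the furan fused at C2–C3, its CO2H on the carbon attached to C2 and the methyl C18 on C4) joined through C5 and C10 to cyclopentane ring B (C5, C6, C8, C9, C10), which shares the C8–C9 bond with a bicyclo[3.2.1]octane made of ring C (C8, C9, C11, C12, C13, C14) and ring D (C8, C14, C13, C16, C15). The hardest atom is C8: an all-carbon quaternary centre common to rings B, C and D, flanked by the benzylic C9–H, the C6 methine that carries the C7 carboxyl, and the bridging methylenes C14 and C15. Of the four stereocentres, the bridgeheads C13 and C8 fix each other, so whichever is made first decides the absolute series; C9 must carry its hydrogen on the face of C15; C6 is benzylic and α to a carboxyl and can be left to equilibration. C13 is awkward in any monocyclic ring C precursor, because its two ring arms differ only at a distance and a late enantioselective addition to a C13 ketone has nothing to read. The tertiary allylic alcohol (13-OH beside the C16=C17 methylene) undergoes Wagner–Meerwein rearrangement to a ring D ketone in strong acid, so the endgame must be basic or neutral. The C7 ester is hindered, and in tetrahydrofluorene intermediates C6–H is about as acidic as a malonate C–H. The feature that opens the key step is that ring D spans ring C from C8 to C13 through C15 and C16 while C8 and C9 can be held as the tetrasubstituted C8=C9 alkene of a tetrahydrofluorene: a carbene at C15, tied to C13 through the C16 carbonyl, sits over that alkene, and the extra C15–C9 bond it makes is benzylic and α to a ketone, hence removable.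

## Retrosynthesis

**Endgame (C16=C17, protecting groups, C6).** Acid 34 is taken back to diester 32, so that ethoxide can equilibrate C6 (33) and hydroxide can cleave both esters without acid touching the allylic alcohol. 32 comes from silyl ether 31, and the C16=C17 bond of 31 is cut to ketone 30. Cutting the methylene here is preferred to carrying it, because the ketone is what the ring D construction leaves. The forward methylenation must tolerate two esters next to a neopentyl ketone.

**C15–C9 (a bond added in the retro direction).** In 30 the C9–H bond is exchanged for a C15–C9 bond, giving cyclopropyl ketone 29. This costs one reductive step forward, but it turns the quaternary C8 from the product of a substitution into the product of a cycloaddition. The forward cleavage must break C15–C9 and not C15–C8, and must put hydrogen on C9 from the C15 face.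

**C15–C8 and C15–C9 (key cut).** Removing both bonds from C15 gives diazoketone 28. The neighbouring polar cuts at C8 were weighed and rejected: no carbonyl group acidifies C8 (C7 acidifies C6), so an alkylation that closes ring D would need an unstabilised neopentyl carbanion. The carbene route asks only for the C8=C9 alkene. 28 is much simpler than 29: a flat tetrahydrofluorene whose one controlling stereocentre is C13. The forward reaction must prefer the alkene to C–H bonds.

**Unmasking C13 and C16.** 28 is the diazomethane adduct of the acid chloride of silyl ether acid 26, which comes from hydroxy acid 24, and 24 is hidden in spiro-dioxolanone 23. The acetal masks the tertiary hydroxyl and the carboxyl in one ring and carries the auxiliary stereocentre. A nitrile or ester at C16 would need several redox steps or could not be told apart from the other two esters.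

**C5–C6 (ring B).** 23 is opened at the aryl–C6 bond to bromide 22 (enolate α-arylation forward). The other ring B cut, C9–C10 by Friedel–Crafts closure, depends on the nucleophilicity of an ester-substituted benzofuran and is kept in reserve. The forward reaction must couple a doubly ortho-substituted aryl bromide.

**C9–C10 (the two halves).** 22 divides into vinyl triflate 19 and aryl iodide 6, the iodide being the more reactive halogen and the bromide the latent one. 6 is the benzofuran from salicylaldehyde 3 and diazoester 4; 3 comes from phenol 1 by formylation (2) and iodination, each at the only position the substituents allow.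

**C6–C8 and the place of the alkene.** Triflate 19 needs C8=C9 tetrasubstituted with the acetate arm on C8. It is taken back through enone ester 17 (conjugate hydride delivers the enolate regiospecifically) and aldol 15 to silyl enol ether 12 and glyoxylate 13. This is longer than a direct alkylation, but at no point does a free ketone enolate exist that could exchange the two arms of ring C.

**C13–C14 and C11–C12 (ring C and the absolute configuration).** 12 is the Diels–Alder adduct of methylidene dioxolanone 10 and siloxydiene 11; 10 comes from (R)-lactic acid 7 through acetal 8. An enantioselective addition to a C13 ketone of a finished tetrahydrofluorene was considered and dropped, because the ketone's flanks are nearly identical and a β,γ-unsaturated C13 ketone would conjugate. In the cycloaddition the face of 10 sets C13 and the regiochemistry writes the difference between the arms into the enol ether.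

## Roads not taken

**Alternative 1:** The cut removes C3–C4 and C10–C5, so rings A and B are made last on a finished C/D bicycle. Forward, heating vinylfuran ynone A1 would add the 3-vinylfuran diene to the tethered alkyne and, with DDQ removing the hydrogens at C3 and C10 in the same operation, give ketone A2.
- Merits: two rings and the whole arene form in one operation, the methyl and the furan ester are placed by the tether, there are no palladium steps, and no tetrahydrofluorene tautomers arise.
- Weak points: A1 already contains C8 with its four carbon substituents, so the hardest atom must be built earlier by other means. The furan must give up its aromaticity next to a quaternary centre. A2 has a ketone at C6, and turning that neopentyl aryl ketone, wedged between C8 and the C18 methyl, into CH–CO2H with the right configuration is a hindered homologation of several steps. The allylic alcohol must survive heat and DDQ.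
- Comparison: this road is better at arene construction (the chosen plan spends three steps on 6 and two palladium steps attaching it) and more convergent at the end. The chosen plan sets against it that one cycloaddition makes C8, ring D and the C13–C8 relationship, and that C7 is present at the right oxidation level from step 7.

**Alternative 2:** The cut is C10–C9. Forward, zerovalent palladium from Pd(OAc)2 and a chiral bisphosphine would insert into the C–Br bond of the achiral dienyl ketone A3, the aryl group would add 5-exo to one of the two enantiotopic alkenes, and formate would reduce the C11–palladium bond to give A4.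
- Merits: absolute configuration comes from a catalyst acting on achiral material, which is better than a stoichiometric auxiliary. C8 and C9 are set together with the cis fusion, and A3 is short to make.
- Weak points: A4 has neither ring D nor the C13 oxygen. Ring D must then be grown from the C8 side chain onto the remaining alkene, with the new C–C bond at C13 and the oxygen also ending on C13, which is the reverse of what carbonyl–alkene closures deliver. The C6 ketone needs the same hindered homologation as in alternative 1. β-Hydride elimination from C11 competes with formate capture.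
- Comparison: this road wins on asymmetric economy and on its early steps. The chosen plan sets against it that its key step delivers the bridged half with C13 at the right oxidation level, at the price of a lactic acid auxiliary and a temporary bond.

**Alternative 3:** The cut is C12–C13. Forward, fluoride would unmask an enolate of the spiro bis(silyloxy)cyclopentene in iodide A5, and the enediol carbon on the C9 side would displace the C12 iodide (6-exo-tet) to give ketone A6, which differs from compound 30 of the chosen route only in the silyl and ester alkyl groups and in having C6 already fixed.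
- Merits: the key step is mild and needs no carbene, no diazomethane and no reductive cleavage. C9 is set beforehand, so the facial question of step 16 does not arise. In these respects it is as good as or better than the chosen plan, and it reaches the same endgame.
- Weak points: A5 needs the symmetric enediol ether on C8, an acyloin-type construction under strongly reducing conditions beside two other esters. C6 and C9 must be made trans and in absolute form by a separate method, since the key step only relays stereochemistry. A fully substituted enolate must form a quaternary carbon by SN2 against O-alkylation and loss of HI.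
- Comparison: the chosen plan sets against it that every stereocentre descends from one early centre (C13), that C8 is made by an intramolecular cycloaddition and not a hindered substitution, and that its precursor is assembled by robust couplings.

Key step: step 15

Remark: atoms are numbered as in the gibberellins throughout; C6 is configurationally labile in the indene intermediates, so compounds 23–32 are carried as both C6 epimers (C6 left open in their SMILES) and C6 is fixed by equilibration in step 19.
Remark: the (R)-acetal is chosen on the assumption that the diene adds to 10 anti to the tert-butyl group, which then gives (13S) as in the target.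

Step 1
Reactants: 1 3-bromo-2-methylphenol
Product: 2 4-bromo-2-hydroxy-3-methylbenzaldehyde
Conditions: MgCl2, Et3N, (CH2O)n, MeCN, reflux; aq. HCl work-up
Reagents that add atoms: paraformaldehyde (as formaldehyde), C=O
Why: Magnesium phenoxide-directed ortho-formylation; the only free ortho position is C6 of the phenol, because the other ortho carbon carries the methyl group.

Step 2
Reactants: 2 4-bromo-2-hydroxy-3-methylbenzaldehyde
Product: 3 4-bromo-2-hydroxy-5-iodo-3-methylbenzaldehyde
Conditions: N-iodosuccinimide, CF3CO2H (cat.), MeCN, rt
Reagents that add atoms: N-iodosuccinimide, O=C1CCC(=O)N1I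
Why: Electrophilic aromatic iodination; C5 is para to the hydroxyl and meta to the formyl group, so both substituents direct to it, while the only other open position is meta to the hydroxyl.

Step 3
Reactants: 3 4-bromo-2-hydroxy-5-iodo-3-methylbenzaldehyde; 4 ethyl diazoacetate
Product: 6 ethyl 6-bromo-5-iodo-7-methyl-1-benzofuran-3-carboxylate, via cyclic hemiacetal 5 (not isolated)
Conditions: HBF4·OEt2 (10 mol %), CH2Cl2, rt; then conc. H2SO4
Reagents that add atoms: none
Why: Acid-catalysed addition of the diazoester to the aldehyde with 1,2-aryl shift gives a 3-hydroxy-2-arylacrylate that closes onto the phenol; H2SO4 dehydrates the hemiacetal to the benzofuran-3-carboxylate (known one-pot benzofuran synthesis from salicylaldehydes). The aldehyde carbon becomes furan C2, so iodine ends at C5 and bromine at C6 of the benzofuran.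

Step 4
Reactants: 7 (R)-lactic acid
Product: 8 (2R,5R)-2-tert-butyl-5-methyl-1,3-dioxolan-4-one
Conditions: t-BuCHO, TsOH·H2O (cat.), H2SO4 (cat.), pentane, reflux (Dean–Stark); recrystallisation at −78 °C
Reagents that add atoms: pivalaldehyde, CC(C)(C)C=O
Why: Acid-catalysed acetalisation of an α-hydroxy acid; the cis acetal is favoured and is purified by crystallisation, so the lactic acid centre sets the acetal carbon as R.

Step 5
Reactants: 8 (2R,5R)-2-tert-butyl-5-methyl-1,3-dioxolan-4-one
Product: 10 (2R)-2-tert-butyl-5-methylidene-1,3-dioxolan-4-one, via bromide 9 (not isolated)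
Conditions: N-bromosuccinimide, AIBN (cat.), cyclohexane, reflux; filter; then Et3N, Et2O, 0 °C → rt
Reagents that add atoms: none
Why: Radical bromination at the captodative C5–H followed by E2 loss of HBr from the methyl group; the acetal carbon is untouched and is now the only stereocentre.

Step 6
Reactants: 10 (2R)-2-tert-butyl-5-methylidene-1,3-dioxolan-4-one; 11 2-(trimethylsilyloxy)buta-1,3-diene
Product: 12 (2R,5S)-2-tert-butyl-8-(trimethylsilyloxy)-1,3-dioxaspiro[4.5]dec-7-en-4-one
Conditions: toluene, 2,6-di-tert-butyl-4-methylphenol (cat.), 100 °C, sealed tube; volatiles removed, used directly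
Reagents that add atoms: none
Why: Thermal Diels–Alder reaction of a 2-siloxydiene with an α-oxyacrylate-type dienophile; the diene should add anti to the tert-butyl group, which sets C13 as S, and the "para" orientation bonds the nucleophilic diene terminus (C11) to the dienophile CH2 (C12), so the enol ether lies at C9=C8 on the C14 arm. Minor facial or regio isomers remain diastereomers as long as the acetal is present and can be removed at 17 or 19.

Step 7
Reactants: 12 (2R,5S)-2-tert-butyl-8-(trimethylsilyloxy)-1,3-dioxaspiro[4.5]dec-7-en-4-one; 13 ethyl glyoxylate
Product: 15 ethyl 2-[(2R,5S)-2-tert-butyl-4,8-dioxo-1,3-dioxaspiro[4.5]decan-7-yl]-2-hydroxyacetate, via silyl ether 14 (not isolated)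
Conditions: Sc(OTf)3 (5 mol %), CH2Cl2, −78 °C; then 1 M HCl, THF, 0 °C
Reagents that add atoms: none
Why: Mukaiyama aldol addition at the enol ether carbon C8 only, with no free enolate that could exchange the two arms; from here the difference between the arms is constitutional. The two new centres (C8 and the carbinol) are not controlled and both become sp2 in steps 8 and 9.

Step 8
Reactants: 15 ethyl 2-[(2R,5S)-2-tert-butyl-4,8-dioxo-1,3-dioxaspiro[4.5]decan-7-yl]-2-hydroxyacetate
Product: 17 ethyl (2E)-2-[(2R,5S)-2-tert-butyl-4,8-dioxo-1,3-dioxaspiro[4.5]decan-7-ylidene]acetate, via mesylate 16 (not isolated)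
Conditions: MsCl, Et3N, CH2Cl2, 0 °C; then DBU, 0 °C → rt
Reagents that add atoms: none
Why: Mesylation and E1cB elimination through the ketone enolate give the doubly conjugated alkylidene ketone; mesylation is faster than any retro-aldol. Isomerisation to the endocyclic enone would be harmless, because step 9 gives the same enolate from either isomer.

Step 9
Reactants: 17 ethyl (2E)-2-[(2R,5S)-2-tert-butyl-4,8-dioxo-1,3-dioxaspiro[4.5]decan-7-ylidene]acetate
Product: 19 ethyl 2-[(2R,5S)-2-tert-butyl-4-oxo-8-(trifluoromethanesulfonyloxy)-1,3-dioxaspiro[4.5]dec-7-en-7-yl]acetate, via lithium enolate 18 (not isolated)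
Conditions: LiBH(s-Bu)3, THF, −78 °C; then PhNTf2, −78 → 0 °C
Reagents that add atoms: N-phenylbis(trifluoromethanesulfonimide), O=S(=O)(N(c1ccccc1)S(=O)(=O)C(F)(F)F)C(F)(F)F
Why: Conjugate reduction with enolate trapping; hydride adds to C6, the unhindered carbon β to the ketone, so the enolate and then the triflate are formed only across C8=C9. The hindered lactone carbonyl is slower than the enone at −78 °C.

Step 10
Reactants: 6 ethyl 6-bromo-5-iodo-7-methyl-1-benzofuran-3-carboxylate; 19 ethyl 2-[(2R,5S)-2-tert-butyl-4-oxo-8-(trifluoromethanesulfonyloxy)-1,3-dioxaspiro[4.5]dec-7-en-7-yl]acetate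
Product: 22 ethyl 6-bromo-5-[(2R,5S)-2-tert-butyl-7-(2-ethoxy-2-oxoethyl)-4-oxo-1,3-dioxaspiro[4.5]dec-7-en-8-yl]-7-methyl-1-benzofuran-3-carboxylate, via arylmagnesium chloride 20 (not isolated), via arylzinc chloride 21 (not isolated)
Conditions: 6, i-PrMgCl·LiCl, THF, −40 °C; ZnCl2, −40 → 0 °C; then 19, Pd(PPh3)4 (5 mol %), THF, 55 °C
Reagents that add atoms: none
Why: Iodine–magnesium exchange is selective for C–I over the hindered C–Br and tolerates the ester at −40 °C; transmetalation to zinc and Negishi coupling with the vinyl triflate form C9–C10. The arylzinc does not attack the lactone, and the flanked C–Br bond is much slower in oxidative addition than the triflate.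

Step 11
Reactants: 22 ethyl 6-bromo-5-[(2R,5S)-2-tert-butyl-7-(2-ethoxy-2-oxoethyl)-4-oxo-1,3-dioxaspiro[4.5]dec-7-en-8-yl]-7-methyl-1-benzofuran-3-carboxylate
Product: 23 spiro-dioxolanone tetrahydrofluorene diester (13S; C6 epimers)
Conditions: Pd2(dba)3 (2.5 mol %), P(t-Bu)3·HBF4 (10 mol %), LiN(SiMe3)2 (2.5 equiv), toluene, 25 → 60 °C; AcOH, −78 °C
Reagents that add atoms: none
Why: Intramolecular palladium-catalysed α-arylation of the ester dienolate closes ring B through C5–C6 by way of a six-membered palladacycle. A Dieckmann attack of C6 on the lactone is excluded because it would put the C8=C9 bond at a bridgehead (Bredt's rule). Cold protonation of the delocalised product enolate at C6 gives the C8=C9 isomer, which should also be the more stable one, since an sp2 C6 would hold the ester in plane between the C18 methyl and C14.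

Step 12
Reactants: 23 spiro-dioxolanone tetrahydrofluorene diester (13S; C6 epimers)
Product: 24 13-hydroxy-16-oic acid of the tetrahydrofluorene diester (13S; C6 epimers)
Conditions: LiOH (3 equiv), THF/H2O 3:1 (degassed), 0 °C → rt; 1 M HCl to pH 3, 0 °C
Reagents that add atoms: lithium hydroxide, [Li+].[OH-]
Why: Saponification of the acylal-type lactone; the hemiacetal then collapses and releases pivalaldehyde. Under these conditions the C7 ester sits as its enolate (C6–H is the most acidic site) and the furan ester is a vinylogous carbonate, so both should be spared; exclusion of air protects the enolate.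

Step 13
Reactants: 24 13-hydroxy-16-oic acid of the tetrahydrofluorene diester (13S; C6 epimers)
Product: 26 13-triethylsilyloxy-16-oic acid (13S; C6 epimers), via bis-silyl compound 25 (not isolated)
Conditions: Et3SiOTf (2.5 equiv), 2,6-lutidine (3 equiv), CH2Cl2, −78 → 0 °C; then MeOH, aq. citric acid, rt
Reagents that add atoms: triethylsilyl trifluoromethanesulfonate, CC[Si](CC)(CC)OS(=O)(=O)C(F)(F)F
Why: The triflate silylates the hindered tertiary hydroxyl and the carboxyl; the silyl ester is hydrolysed in the mildly acidic work-up, which leaves the tertiary silyl ether. Lutidine is too weak a base to move the C8=C9 double bond.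

Step 14
Reactants: 26 13-triethylsilyloxy-16-oic acid (13S; C6 epimers)
Product: 28 C13 triethylsilyloxy diazoketone of the tetrahydrofluorene (13S; C6 epimers), via acid chloride 27 (not isolated)
Conditions: 1-chloro-N,N,2-trimethylprop-1-en-1-amine, CH2Cl2, 0 °C → rt; then CH2N2 (3 equiv), Et2O, 0 °C
Reagents that add atoms: diazomethane, C=[N+]=[N-]
Why: The chloroenamine forms the acid chloride under neutral conditions, so the silyl ether and the acidic C6–H are undisturbed; acylation of diazomethane (first stage of the Arndt–Eistert sequence) gives the diazoketone, with the excess reagent taking up HCl.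

Step 15
Reactants: 28 C13 triethylsilyloxy diazoketone of the tetrahydrofluorene (13S; C6 epimers)
Product: 29 cyclopropyl ketone with ring D closed (13S; C15 bonded to C8 and C9; C6 epimers)
Conditions: Rh2(OAc)4 (1 mol %), CH2Cl2, rt, slow addition of 28 (syringe pump)
Reagents that add atoms: none
Why: Rh2(OAc)4 decomposes the diazoketone to an electrophilic rhodium carbenoid at C15, which adds in one asynchronous step across the electron-rich, styrene-type C8=C9 bond. The closest known reaction type is the intramolecular cyclopropanation of cyclohex-3-enyl diazomethyl ketones to tricyclo[3.2.1.0(2,7)]octan-6-ones used in trachylobane and kaurane work, here on a tetrasubstituted aryl-conjugated alkene. Ring D closes as a five-membered ring through C15–C8 (exo attack of the chain C15–C16–C13–C14), and the cyclopropane closes with it through C15–C9, which also completes a six-membered ring through C16, C13, C12 and C11. C8, C9 and C15 become stereocentres and all three are set by C13: the two-atom tether lets C15 reach only the alkene face that carries the C13–C16 bond, and the addition is cis. C6 is not controlled and both epimers react. The step needs cyclopropanation to win over allylic C–H insertion at C11, Wolff rearrangement and carbene dimerisation: the acyl group is pseudo-axial in the reactive half-chair and holds C15 over the π bond, the alkene is the most nucleophilic site within reach, and slow addition keeps the carbenoid dilute; Cu(acac)2 in hot toluene is the alternative catalyst if insertion shows. The C13 oxygen is silylated so that O–H insertion cannot occur.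

Step 16
Reactants: 29 cyclopropyl ketone with ring D closed (13S; C15 bonded to C8 and C9; C6 epimers)
Product: 30 16-oxo 13-triethylsilyloxy diester (8R,9R,13S; C6 epimers)
Conditions: SmI2 (2.5 equiv), THF, MeOH (5 equiv), −78 → 0 °C
Reagents that add atoms: none
Why: Reductive cleavage of a cyclopropyl ketone: the C16 ketyl opens C15–C9, the bond that overlaps with the carbonyl π system (C15–C8 lies near the carbonyl plane in the five-membered ring) and that gives the benzylic C9 radical. A second electron and methanol put hydrogen on C9 from the face C15 has left, which is flanked only by the flat samarium enolate and leads to the chair bicyclo[3.2.1]octane with cis-fused ring B. The bridgehead C13–O bond is not eliminated, because the enolate that would result is forbidden by Bredt's rule.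

Step 17
Reactants: 30 16-oxo 13-triethylsilyloxy diester (8R,9R,13S; C6 epimers)
Product: 31 16-methylidene 13-triethylsilyloxy diester (C6 epimers)
Conditions: Ph3PCH3Br (3 equiv), KOt-Bu (2.8 equiv), THF, rt; then 30, rt → 50 °C
Reagents that add atoms: methyltriphenylphosphonium bromide, C[P+](c1ccccc1)(c1ccccc1)c1ccccc1.[Br-]
Why: Wittig methylenation of the hindered ring D ketone, the standard way to the 16-methylene group in gibberellin-type bicycles; the ylide does not attack the esters, and any epimerisation at C6 is harmless.

Step 18
Reactants: 31 16-methylidene 13-triethylsilyloxy diester (C6 epimers)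
Product: 32 diethyl ester of pharbinilic acid (C6 epimers)
Conditions: Bu4NF (1 M in THF), THF, rt
Reagents that add atoms: none
Why: Fluoride cleaves the tertiary triethylsilyl ether without acid, so the allylic tertiary alcohol is not exposed to rearrangement.

Step 19
Reactants: 32 diethyl ester of pharbinilic acid (C6 epimers)
Product: 34 pharbinilic acid, via 6R diester 33 (not isolated)
Conditions: NaOEt (0.3 equiv), EtOH, 50 °C; then LiOH (6 equiv), H2O, 70 °C; 0.5 M HCl to pH 3, 0 °C
Reagents that add atoms: lithium hydroxide, [Li+].[OH-]
Why: Ethoxide equilibrates the benzylic α-ester centre C6 to the epimer with the ester on the face of H9 and C15, away from C11 and C14, and this less hindered epimer is also the one that saponifies faster. Hydroxide then cleaves both ethyl esters, and cold dilute acid liberates the diacid without touching the allylic alcohol.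

## Compound list

1 | 3-bromo-2-methylphenol | Cc1c(O)cccc1Br | starting material
2 | 4-bromo-2-hydroxy-3-methylbenzaldehyde | Cc1c(O)c(C=O)ccc1Br | intermediate
3 | 4-bromo-2-hydroxy-5-iodo-3-methylbenzaldehyde | Cc1c(O)c(C=O)cc(I)c1Br | intermediate
4 | ethyl diazoacetate | CCOC(=O)C=[N+]=[N-] | starting material
5 | ethyl 6-bromo-2-hydroxy-5-iodo-7-methyl-2,3-dihydro-1-benzofuran-3-carboxylate (cyclic hemiacetal, stereocentres not controlled) | CCOC(=O)C1C(O)Oc2c(C)c(Br)c(I)cc12 | intermediate
6 | ethyl 6-bromo-5-iodo-7-methyl-1-benzofuran-3-carboxylate | CCOC(=O)c1coc2c(C)c(Br)c(I)cc12 | intermediate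
7 | (R)-lactic acid | C[C@@H](O)C(=O)O | starting material
8 | (2R,5R)-2-tert-butyl-5-methyl-1,3-dioxolan-4-one (cis) | C[C@H]1O[C@@H](C(C)(C)C)OC1=O | intermediate
9 | (2S)-5-bromo-2-tert-butyl-5-methyl-1,3-dioxolan-4-one, bromine trans to tert-butyl | C[C@@]1(Br)O[C@@H](C(C)(C)C)OC1=O | intermediate
10 | (2R)-2-tert-butyl-5-methylidene-1,3-dioxolan-4-one | C=C1O[C@@H](C(C)(C)C)OC1=O | intermediate
11 | 2-(trimethylsilyloxy)buta-1,3-diene | C=CC(=C)O[Si](C)(C)C | starting material
12 | (2R,5S)-2-tert-butyl-8-(trimethylsilyloxy)-1,3-dioxaspiro[4.5]dec-7-en-4-one (spiro carbon = C13) | C[Si](C)(C)OC1=CC[C@]2(CC1)O[C@@H](C(C)(C)C)OC2=O | intermediate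
13 | ethyl glyoxylate | CCOC(=O)C=O | starting material
14 | trimethylsilyl ether of aldol 15 (diastereomers at ring C7 and the carbinol carbon) | CCOC(=O)C(O[Si](C)(C)C)C1C[C@]2(CCC1=O)O[C@@H](C(C)(C)C)OC2=O | intermediate
15 | ethyl 2-[(2R,5S)-2-tert-butyl-4,8-dioxo-1,3-dioxaspiro[4.5]decan-7-yl]-2-hydroxyacetate (diastereomers at ring C7 and the carbinol carbon) | CCOC(=O)C(O)C1C[C@]2(CCC1=O)O[C@@H](C(C)(C)C)OC2=O | intermediate
16 | methanesulfonate of aldol 15 | CCOC(=O)C(OS(C)(=O)=O)C1C[C@]2(CCC1=O)O[C@@H](C(C)(C)C)OC2=O | intermediate
17 | ethyl (2E)-2-[(2R,5S)-2-tert-butyl-4,8-dioxo-1,3-dioxaspiro[4.5]decan-7-ylidene]acetate | CCOC(=O)/C=C1\C[C@]2(CCC1=O)O[C@@H](C(C)(C)C)OC2=O | intermediate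
18 | lithium enolate of the ring ketone across C8=C9 (precursor of 19) | [Li+].CCOC(=O)CC1=C([O-])CC[C@@]2(C1)O[C@@H](C(C)(C)C)OC2=O | intermediate
19 | ethyl 2-[(2R,5S)-2-tert-butyl-4-oxo-8-(trifluoromethanesulfonyloxy)-1,3-dioxaspiro[4.5]dec-7-en-7-yl]acetate | CCOC(=O)CC1=C(OS(=O)(=O)C(F)(F)F)CC[C@@]2(C1)O[C@@H](C(C)(C)C)OC2=O | intermediate
20 | [6-bromo-3-(ethoxycarbonyl)-7-methyl-1-benzofuran-5-yl]magnesium chloride | CCOC(=O)c1coc2c(C)c(Br)c([Mg]Cl)cc12 | intermediate
21 | [6-bromo-3-(ethoxycarbonyl)-7-methyl-1-benzofuran-5-yl]zinc chloride | CCOC(=O)c1coc2c(C)c(Br)c([Zn]Cl)cc12 | intermediate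
22 | ethyl 6-bromo-5-[(2R,5S)-2-tert-butyl-7-(2-ethoxy-2-oxoethyl)-4-oxo-1,3-dioxaspiro[4.5]dec-7-en-8-yl]-7-methyl-1-benzofuran-3-carboxylate | CCOC(=O)CC1=C(c3cc4c(C(=O)OCC)coc4c(C)c3Br)CC[C@@]2(C1)O[C@@H](C(C)(C)C)OC2=O | intermediate
23 | tetrahydrofluorene with rings A, B and C and the furan as in 34: C8=C9 alkene, CO2Et on the furan carbon and on C6 (both C6 epimers), C13 (S) as spiro carbon of a (2R)-2-tert-butyl-1,3-dioxolan-4-one whose carbonyl is C16 | CCOC(=O)C1C2=C(CC[C@@]3(C2)O[C@@H](C(C)(C)C)OC3=O)c2cc3c(C(=O)OCC)coc3c(C)c12 | intermediate
24 | as 23, but C13 (S) bears OH and CO2H (C16); both C6 epimers | CCOC(=O)C1C2=C(CC[C@](O)(C2)C(=O)O)c2cc3c(C(=O)OCC)coc3c(C)c12 | intermediate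
25 | triethylsilyl ether triethylsilyl ester of 24 | CCOC(=O)C1C2=C(CC[C@](O[Si](CC)(CC)CC)(C2)C(=O)O[Si](CC)(CC)CC)c2cc3c(C(=O)OCC)coc3c(C)c12 | intermediate
26 | as 24, but C13 bears OSiEt3 and CO2H; both C6 epimers | CCOC(=O)C1C2=C(CC[C@](O[Si](CC)(CC)CC)(C2)C(=O)O)c2cc3c(C(=O)OCC)coc3c(C)c12 | intermediate
27 | acid chloride of 26 | CCOC(=O)C1C2=C(CC[C@](O[Si](CC)(CC)CC)(C2)C(=O)Cl)c2cc3c(C(=O)OCC)coc3c(C)c12 | intermediate
28 | diazoketone: as 26, but C13 (S) bears OSiEt3 and C(=O)CHN2 (C16 carbonyl, C15 diazo carbon); both C6 epimers | CCOC(=O)C1C2=C(CC[C@](O[Si](CC)(CC)CC)(C2)C(=O)C=[N+]=[N-])c2cc3c(C(=O)OCC)coc3c(C)c12 | intermediate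
29 | cyclopropyl ketone: C15 bonded to C8 and C9 on the face of ring C that carries C16, ketone at C16, OSiEt3 on C13 (S), CO2Et on C6 (both epimers) and on the furan | O=C1[C@@H]4[C@]23C[C@@]1(O[Si](CC)(CC)CC)CC[C@@]24c1cc2c(C(=O)OCC)coc2c(C)c1C3C(=O)OCC | intermediate
30 | 16-ketone: skeleton of 34 with C16=O in place of the methylene, OSiEt3 on C13, H9 cis to C15 (8R,9R,13S), diethyl ester, both C6 epimers | O=C1C[C@]23C[C@@]1(O[Si](CC)(CC)CC)CC[C@H]2c1cc2c(C(=O)OCC)coc2c(C)c1C3C(=O)OCC | intermediate
31 | 13-O-triethylsilyl diethyl ester of pharbinilic acid, both C6 epimers | C=C1C[C@]23C[C@@]1(O[Si](CC)(CC)CC)CC[C@H]2c1cc2c(C(=O)OCC)coc2c(C)c1C3C(=O)OCC | intermediate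
32 | diethyl ester of pharbinilic acid, both C6 epimers | C=C1C[C@]23C[C@@]1(O)CC[C@H]2c1cc2c(C(=O)OCC)coc2c(C)c1C3C(=O)OCC | intermediate
33 | diethyl ester of pharbinilic acid (6R,8S,9R,13S) | C=C1C[C@]23C[C@@]1(O)CC[C@H]2c1cc2c(C(=O)OCC)coc2c(C)c1[C@@H]3C(=O)OCC | intermediate
34 | pharbinilic acid (6R,8S,9R,13S in gibberellin numbering) | C=C1C[C@]23C[C@@]1(O)CC[C@H]2c1cc2c(C(=O)O)coc2c(C)c1[C@@H]3C(=O)O | target

## Step count and risks

Total: 19 steps. Longest linear sequence: 16 steps (steps 4–19, from (R)-lactic acid 7); steps 1–3 make aryl iodide 6, which joins at step 10.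

**Step 15 (key step).** What may go wrong: insertion of the carbenoid into the allylic C11–H bond, or dimerisation, in place of addition to the hindered tetrasubstituted alkene. The acyl group must be pseudo-axial for either pathway, and in one C6 epimer the ester lies on the reacting face.
Fallback: starting from 28, anhydrous HBr in Et2O at −20 °C would replace the diazo group and give bromomethyl ketone F1. Slow addition of Bu3SnH with AIBN in benzene at 80 °C would then generate the α-keto radical at C15, which should add 5-exo to C8 (giving the benzylic C9 radical) and take hydrogen at C9. This closes ring D without a cyclopropane and rejoins the route at 30.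

**Step 16.** What may go wrong: protonation of C9 from the ring C side (the C14 face), giving the 9-epimer, or reduction of the ketone without ring opening. The two faces of the C9 anion differ only by the enolate on one side and the C14 methylene on the other.

**Step 11.** What may go wrong: slow oxidative addition into the doubly ortho-substituted C–Br bond, leading to protodebromination; attack on the lactone during the long exposure to amide base; or protonation of the delocalised enolate at C9, so that the double bond ends at C6=C8.
Fallback: a Friedel–Crafts closure of ring B at C9–C10, starting from 17 and 2.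
- Aldehyde 2 and diazoester 4 under the conditions of step 3 would give ethyl 6-bromo-7-methyl-1-benzofuran-3-carboxylate F2.
- Miyaura borylation (B2pin2, PdCl2(dppf), KOAc, dioxane, 90 °C) would give pinacol boronate F3.
- Rhodium-catalysed conjugate addition of F3 to 17 ([Rh(cod)Cl]2, K3PO4, dioxane/H2O, 50 °C) should place the aryl group on C6, β to the ketone, to give keto diester F4.
- MeSO3H in CH2Cl2 would close the ring from the position para to the furan oxygen onto the C9 ketone and dehydrate to the C8=C9 alkene, the only isomer accessible under acid. This is 23.

**Step 6.** What may go wrong: low reactivity of the simple 2-siloxydiene toward the α-oxyacrylate at temperatures the silyl enol ether tolerates, and loss of regiochemical integrity of the enol ether (hydrolysis or isomerisation). The latter erases the difference between the two ring arms, which is the only record of the C13 configuration.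
Fallback: starting from 10, a more reactive diene and an enone to carry the arm assignment.
- trans-1-Methoxy-3-(trimethylsilyloxy)buta-1,3-diene in toluene at 60 °C would give cycloadduct F5 with the same facial and regiochemical sense.
- Dilute HCl in THF would convert F5 into enone F6.
- I2 and pyridine would give iodoenone F7.
- Palladium-catalysed coupling with BrZnCH2CO2Et (Pd(PPh3)4, THF, 50 °C) would give enone ester F8.
- LiBH(s-Bu)3 followed by PhNTf2, as in step 9, would add hydride at C14 and give triflate 19, where the route resumes.

## Further compounds

F1 | step 15 | bromomethyl ketone: as 28 with C(=O)CH2Br on C13 (13S; C6 epimers) | CCOC(=O)C1C2=C(CC[C@](O[Si](CC)(CC)CC)(C2)C(=O)CBr)c2cc3c(C(=O)OCC)coc3c(C)c12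
F2 | step 11 | ethyl 6-bromo-7-methyl-1-benzofuran-3-carboxylate | CCOC(=O)c1coc2c(C)c(Br)ccc12
F3 | step 11 | ethyl 7-methyl-6-(4,4,5,5-tetramethyl-1,3,2-dioxaborolan-2-yl)-1-benzofuran-3-carboxylate | CCOC(=O)c1coc2c(C)c(B3OC(C)(C)C(C)(C)O3)ccc12
F4 | step 11 | ethyl 6-{2-ethoxy-2-oxo-1-[(2R,5S)-2-tert-butyl-4,8-dioxo-1,3-dioxaspiro[4.5]decan-7-yl]ethyl}-7-methyl-1-benzofuran-3-carboxylate (diastereomers at C6 and C8) | CCOC(=O)C(c1ccc2c(C(=O)OCC)coc2c1C)C1C[C@]2(CCC1=O)O[C@@H](C(C)(C)C)OC2=O
F5 | step 6 | (2R,5S)-2-tert-butyl-6-methoxy-8-(trimethylsilyloxy)-1,3-dioxaspiro[4.5]dec-7-en-4-one (methoxy carbon not controlled) | COC1C=C(O[Si](C)(C)C)CC[C@]12O[C@@H](C(C)(C)C)OC2=O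
F6 | step 6 | (2R,5S)-2-tert-butyl-1,3-dioxaspiro[4.5]dec-6-ene-4,8-dione | O=C1C=C[C@]2(CC1)O[C@@H](C(C)(C)C)OC2=O
F7 | step 6 | (2R,5S)-2-tert-butyl-7-iodo-1,3-dioxaspiro[4.5]dec-6-ene-4,8-dione | O=C1C(I)=C[C@]2(CC1)O[C@@H](C(C)(C)C)OC2=O
F8 | step 6 | ethyl 2-[(2R,5S)-2-tert-butyl-4,8-dioxo-1,3-dioxaspiro[4.5]dec-6-en-7-yl]acetate | CCOC(=O)CC1=C[C@]2(CCC1=O)O[C@@H](C(C)(C)C)OC2=O
A1 | alternative 1 | vinylfuran ynone: C/D bicycle with but-2-ynoyl on C8 and 2-(4-methoxycarbonylfuran-3-yl)vinyl on C9 | C=C1C[C@]2(C(=O)C#CC)C[C@@]1(O)CC[C@H]2C=Cc1cocc1C(=O)OC
A2 | alternative 1 | benzofuran tetracycle with C6 ketone (furan methyl ester) | C=C1C[C@]23C[C@@]1(O)CC[C@H]2c1cc2c(C(=O)OC)coc2c(C)c1C3=O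
A3 | alternative 2 | achiral aryl bromide: 1-aroyl-1-(2-silyloxyethyl)cyclohexa-2,5-diene | CC(C)(C)[Si](C)(C)OCCC1(C=CCC=C1)C(=O)c1c(C)c2occ(C(=O)OCC)c2cc1Br
A4 | alternative 2 | cis-fused tetrahydrofluorenone with C8 and C9 set | CC(C)(C)[Si](C)(C)OCC[C@]12C=CCC[C@H]1c1cc3c(C(=O)OCC)coc3c(C)c1C2=O
A5 | alternative 3 | iodide with spiro 1,2-bis(trimethylsilyloxy)cyclopentene on C8, 2-iodoethyl on C9 and CO2Me on C6 (trans) | ICC[C@H]1c2cc3c(C(=O)OCC)coc3c(C)c2[C@H](C(=O)OC)C12CC(O[Si](C)(C)C)=C(O[Si](C)(C)C)C2
A6 | alternative 3 | 13-trimethylsilyloxy 16-ketone with rings C and D closed | O=C1C[C@]23C[C@@]1(O[Si](C)(C)C)CC[C@H]2c1cc2c(C(=O)OCC)coc2c(C)c1[C@@H]3C(=O)OC
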